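**Retrosynthetic overview** (labdane numbering: Br at C3, ring fusion C5/C10, carbinol C8, side chain on C9)
1. Target 12 ⇐ ester reduction ⇐ Horner–Wadsworth–Emmons olefination (C13=C14) of the bicyclic hydroxy ketone 9.
2. 9 ⇐ one enantioselective bromonium cascade on the acyclic (5E,9E)-trienone 7: ring A closes first (C4–C5), ring B second (C9–C10), and the ketone oxygen caps C8 as a transient dihydropyran (ring C) that is opened by hydrolysis.
3. 7 ⇐ key C–C bond C9–C11: the ketone homoenolate released from 1-methylcyclopropanol 6 (nucleophilic β-carbon) joins the E-alkenyl iodide 5, so two normally electrophilic carbons are coupled and the E-trisubstituted alkene is delivered isomerically pure.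
4. 5 ⇐ syn-methylalumination/iodination of enyne 3 ⇐ commercial (E)-geranylacetone 1.

Assumption: the thiophosphoramide catalyst antipode that gives the (6R)-bromide series is identified in a test run.

**Step 1**
Reactants: 1 (5E)-6,10-dimethylundeca-5,9-dien-2-one ((E)-geranylacetone)
Product: 3 (5E)-6,10-dimethylundeca-5,9-dien-1-yne, via enol diethyl phosphate 2 (not isolated)
Conditions: LiN(iPr)2 (1.05 equiv), THF, −78 °C; ClP(O)(OEt)2, −78 → 23 °C; then LiN(iPr)2 (2.3 equiv), THF, −78 → 23 °C; H2O
Reagents that add atoms: none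
Why: Kinetic deprotonation at the methyl group gives the terminal enol phosphate, and base-induced elimination of diethyl phosphate (Negishi conversion of a methyl ketone into a terminal alkyne) gives the 1-alkyne without touching the E-trisubstituted alkene.

**Step 2**
Reactants: 3 (5E)-6,10-dimethylundeca-5,9-dien-1-yne
Product: 5 (1E,5E)-1-iodo-2,6,10-trimethylundeca-1,5,9-triene, via alkenyldimethylalane 4 (not isolated)
Conditions: Me3Al (2 equiv), Cp2ZrCl2 (0.25 equiv), ClCH2CH2Cl, 23 °C; then I2, THF, −30 → 0 °C
Reagents that add atoms: trimethylaluminium C[Al](C)C; iodine [I][I]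
Why: Zirconium-catalysed syn-methylalumination (Negishi carboalumination) puts the methyl group on the internal and aluminium on the terminal alkyne carbon on the same face, and iodinolysis of the carbon–aluminium bond with retention fixes the new trisubstituted alkene as E.

**Step 3 (key step)**
Reactants: 5 (1E,5E)-1-iodo-2,6,10-trimethylundeca-1,5,9-triene; 6 1-methylcyclopropan-1-ol
Product: 7 (5E,9E)-6,10,14-trimethylpentadeca-5,9,13-trien-2-one
Conditions: Pd(OAc)2 (5 mol %), XPhos (2-dicyclohexylphosphino-2',4',6'-triisopropylbiphenyl, 10 mol %), Cs2CO3 (2 equiv), 6 (2 equiv), PhMe, 60 °C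
Reagents that add atoms: 1-methylcyclopropan-1-ol CC1(O)CC1
Why: Proposed new method: oxidative addition of the alkenyl iodide to zerovalent palladium, exchange of iodide for the cyclopropanolate and strain-driven β-carbon elimination give an alkenyl(3-oxobutyl)palladium homoenolate, whose β-carbon (normally an electrophilic position of the ketone) reductively eliminates onto the alkenyl carbon with retention of the E geometry, the bulky biaryl phosphine being chosen so that reductive elimination outruns β-hydride loss to methyl vinyl ketone; the closest known reaction type is the palladium-catalysed ring-opening cross-coupling of cyclopropanol-derived ketone homoenolates with aryl halides.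

**Step 4**
Reactants: 7 (5E,9E)-6,10,14-trimethylpentadeca-5,9,13-trien-2-one
Product: 9 4-[(1S,2S,4aS,6R,8aR)-6-bromo-2-hydroxy-2,5,5,8a-tetramethyldecahydronaphthalen-1-yl]butan-2-one, via bromo enol ether 8 (not isolated)
Conditions: 3,3'-bis(2,4,6-triisopropylphenyl)-1,1'-binaphthyl-2,2'-diyl N-triflylthiophosphoramide (10 mol %, enantiomer chosen for the configuration of 9), 1,3-dibromo-5,5-dimethylhydantoin (0.55 equiv), PhMe/CH2Cl2, −78 °C; then 1 M HCl, THF, 23 °C; recrystallisation to raise the ee
Reagents that add atoms: 1,3-dibromo-5,5-dimethylhydantoin CC1(C)N(Br)C(=O)N(Br)C1=O; water O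
Why: Proposed new method: the chiral P=S Lewis base takes Br+ from the hydantoin and delivers it to one face of the terminal alkene (sets C3), the bromonium ion is opened by two anti additions across the E alkenes through a chair–chair transition state (Stork–Eschenmoser bromonium polyene cyclisation; sets the trans ring fusion C5/C10 and C9, Br equatorial), the ketone oxygen captures the C8 cation from the equatorial side (sets C8) to give enol ether 8, and aqueous acid opens 8 to the hydroxy ketone; the closest known reaction types are the catalytic asymmetric bromocyclisation of aryl-terminated polyenes with this catalyst class and the racemic ketone-terminated cyclisation of geranyl- and farnesylacetone to cyclic enol ethers.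

**Step 5**
Reactants: 9 4-[(1S,2S,4aS,6R,8aR)-6-bromo-2-hydroxy-2,5,5,8a-tetramethyldecahydronaphthalen-1-yl]butan-2-one; 10 triethyl phosphonoacetate
Product: 11 ethyl (2E)-5-[(1S,2S,4aS,6R,8aR)-6-bromo-2-hydroxy-2,5,5,8a-tetramethyldecahydronaphthalen-1-yl]-3-methylpent-2-enoate
Conditions: 10 (3 equiv), NaH (3.5 equiv), THF, 0 → 65 °C; SiO2 chromatography to remove the minor 2Z ester
Reagents that add atoms: triethyl phosphonoacetate CCOC(=O)CP(=O)(OCC)OCC
Why: Horner–Wadsworth–Emmons olefination of the unhindered methyl ketone puts the ester trans to the larger chain (E favoured, expected about 4–5:1), while the tertiary alkoxide and the equatorial bromide, which has no antiperiplanar hydrogen for elimination, stay intact.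

**Step 6**
Reactants: 11 ethyl (2E)-5-[(1S,2S,4aS,6R,8aR)-6-bromo-2-hydroxy-2,5,5,8a-tetramethyldecahydronaphthalen-1-yl]-3-methylpent-2-enoate
Product: 12 (1S,2S,4aS,6R,8aR)-6-bromo-1-[(3E)-5-hydroxy-3-methylpent-3-en-1-yl]-2,5,5,8a-tetramethyldecahydronaphthalen-2-ol
Conditions: i-Bu2AlH (4 equiv), CH2Cl2, −78 → −40 °C; aq. potassium sodium tartrate
Reagents that add atoms: none
Why: 1,2-Reduction of the conjugated ester by the aluminium hydride gives the allylic alcohol without changing the alkene geometry, the secondary bromide or any stereocentre.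

**Compound list**
1 | (5E)-6,10-dimethylundeca-5,9-dien-2-one ((E)-geranylacetone) | CC(=O)CC/C=C(\C)CCC=C(C)C | starting material
2 | diethyl (5E)-6,10-dimethylundeca-1,5,9-trien-2-yl phosphate | C=C(OP(=O)(OCC)OCC)CC/C=C(\C)CCC=C(C)C | intermediate
3 | (5E)-6,10-dimethylundeca-5,9-dien-1-yne | C#CCC/C=C(\C)CCC=C(C)C | intermediate
4 | dimethyl[(1E,5E)-2,6,10-trimethylundeca-1,5,9-trien-1-yl]alane | C[Al](C)/C=C(\C)CC/C=C(\C)CCC=C(C)C | intermediate
5 | (1E,5E)-1-iodo-2,6,10-trimethylundeca-1,5,9-triene | I/C=C(\C)CC/C=C(\C)CCC=C(C)C | intermediate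
6 | 1-methylcyclopropan-1-ol | CC1(O)CC1 | starting material
7 | (5E,9E)-6,10,14-trimethylpentadeca-5,9,13-trien-2-one | CC(=O)CC/C=C(\C)CC/C=C(\C)CCC=C(C)C | intermediate
8 | (3R,5S,8S,9S,10R)-3-bromo-8,13-epoxy-14,15-dinorlabd-12-ene (tricyclic enol ether: former ketone oxygen bonded to C8, C12=C13 in the new dihydropyran ring) | CC1=CC[C@H]2[C@]3(C)CC[C@@H](Br)C(C)(C)[C@H]3CC[C@]2(C)O1 | intermediate
9 | 4-[(1S,2S,4aS,6R,8aR)-6-bromo-2-hydroxy-2,5,5,8a-tetramethyldecahydronaphthalen-1-yl]butan-2-one | CC(=O)CC[C@H]1[C@]2(C)CC[C@@H](Br)C(C)(C)[C@H]2CC[C@]1(C)O | intermediate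
10 | triethyl phosphonoacetate | CCOC(=O)CP(=O)(OCC)OCC | starting material
11 | ethyl (2E)-5-[(1S,2S,4aS,6R,8aR)-6-bromo-2-hydroxy-2,5,5,8a-tetramethyldecahydronaphthalen-1-yl]-3-methylpent-2-enoate | C/C(=C\C(=O)OCC)CC[C@H]1[C@]2(C)CC[C@@H](Br)C(C)(C)[C@H]2CC[C@]1(C)O | intermediate
12 | (1S,2S,4aS,6R,8aR)-6-bromo-1-[(3E)-5-hydroxy-3-methylpent-3-en-1-yl]-2,5,5,8a-tetramethyldecahydronaphthalen-2-ol | C/C(=C\CO)CC[C@H]1[C@]2(C)CC[C@@H](Br)C(C)(C)[C@H]2CC[C@]1(C)O | target

**Total step count:** 6. **Longest linear sequence:** 6 steps (1 → 3 → 5 → 7 → 9 → 11 → 12); 6 and 10 are purchased.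

**Three steps most likely to fail, each with a fallback**

Step 3 (key coupling). The alkylpalladium homoenolate may lose β-hydride faster than it couples, or the cyclopropanol may simply isomerise to butanone. The fallback keeps the same bond but uses a stoichiometric, protected homoenolate. It sets out from 5. The Grignard reagent [2-(2-methyl-1,3-dioxolan-2-yl)ethyl]magnesium bromide F1 is made from commercial 2-(2-bromoethyl)-2-methyl-1,3-dioxolane and Mg in THF. It is coupled with 5 under PdCl2(dppf) catalysis (THF, 23 °C) to give the ketal 2-methyl-2-[(3E,7E)-4,8,12-trimethyltrideca-3,7,11-trien-1-yl]-1,3-dioxolane F2. Hydrolysis (pyridinium tosylate, acetone/water, 50 °C) brings the route back at 7.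

Step 4 (asymmetric bromocyclisation). The catalyst has not been shown on a ketone-terminated triene. Enantioselectivity, selectivity for the terminal alkene, or over-bromination of enol ether 8 could each be a problem. The fallback separates ring formation from carbon–bromine bond formation. It sets out from 7. Hg(OTf)2 complexed by (R,R)- or (S,S)-2,2'-isopropylidenebis(4-phenyl-2-oxazoline) (CH2Cl2, −78 °C) triggers the same chair–chair cascade through a mercurinium ion. Brine and dilute HCl then give the organomercurial 4-[(1S,2S,4aS,6R,8aR)-6-(chloromercurio)-2-hydroxy-2,5,5,8a-tetramethyldecahydronaphthalen-1-yl]butan-2-one F3, which is recrystallised. The carbon–mercury bond is replaced by bromine with retention (Br2, LiBr, pyridine, 0 °C, dark), and the route is rejoined at 9.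

Step 5 (olefination). The E/Z ratio may be low or the isomers hard to separate. The fallback builds the alkene by stereospecific carbometalation instead of olefination. It sets out from 9. LiN(iPr)2 (2.1 equiv) and ClP(O)(OEt)2 in THF at −78 °C give the enol phosphate diethyl 4-[(1S,2S,4aS,6R,8aR)-6-bromo-2-hydroxy-2,5,5,8a-tetramethyldecahydronaphthalen-1-yl]but-1-en-2-yl phosphate F4. More LiN(iPr)2 eliminates it to the alkyne (1S,2S,4aS,6R,8aR)-6-bromo-1-(but-3-yn-1-yl)-2,5,5,8a-tetramethyldecahydronaphthalen-2-ol F5. Me3Al (3 equiv) with Cp2ZrCl2 adds methyl and aluminium syn to give the alkenyldimethylalane (oxygen at C8 carried as its dimethylaluminium alkoxide) F6. Trapping with ethyl chloroformate gives the ester as the pure E isomer, and the route is rejoined at 11.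

**Further compounds**
F1 | step 3 | [2-(2-methyl-1,3-dioxolan-2-yl)ethyl]magnesium bromide | CC1(CC[Mg]Br)OCCO1
F2 | step 3 | 2-methyl-2-[(3E,7E)-4,8,12-trimethyltrideca-3,7,11-trien-1-yl]-1,3-dioxolane | CC1(CC/C=C(\C)CC/C=C(\C)CCC=C(C)C)OCCO1
F3 | step 4 | 4-[(1S,2S,4aS,6R,8aR)-6-(chloromercurio)-2-hydroxy-2,5,5,8a-tetramethyldecahydronaphthalen-1-yl]butan-2-one | CC(=O)CC[C@H]1[C@]2(C)CC[C@@H]([Hg]Cl)C(C)(C)[C@H]2CC[C@]1(C)O
F4 | step 5 | diethyl 4-[(1S,2S,4aS,6R,8aR)-6-bromo-2-hydroxy-2,5,5,8a-tetramethyldecahydronaphthalen-1-yl]but-1-en-2-yl phosphate | C=C(OP(=O)(OCC)OCC)CC[C@H]1[C@]2(C)CC[C@@H](Br)C(C)(C)[C@H]2CC[C@]1(C)O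
F5 | step 5 | (1S,2S,4aS,6R,8aR)-6-bromo-1-(but-3-yn-1-yl)-2,5,5,8a-tetramethyldecahydronaphthalen-2-ol | C#CCC[C@H]1[C@]2(C)CC[C@@H](Br)C(C)(C)[C@H]2CC[C@]1(C)O
F6 | step 5 | (E)-alkenyldimethylalane of the side chain, C8 oxygen as dimethylaluminium alkoxide | C[Al](C)/C=C(\C)CC[C@H]1[C@]2(C)CC[C@@H](Br)C(C)(C)[C@H]2CC[C@]1(C)O[Al](C)C
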